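## Retrosynthetic overview
- 19 ⇐ 18 (three aryl silyl ethers removed) ⇐ chromone 12 + boronic acid 17. The C2–aryl bond and the 2S centre are made last, by ligand-controlled rhodium 1,4-addition under neutral conditions.
- Chromone 11 is an isomer of dienyl pyranopyrandione 9. Ring C closes when the only free OH of a 4-hydroxy-2-pyranone attacks an enaminone. Ring A is then built from the six carbons of the old pyranone (lactone enolate → acylketene → C–C closure). Both closures happen in one flask.
- O1 is fixed before ring A exists, so the side chain can only end up at C6, never at C8.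
- Pyranone 7 ⇐ dehydroacetic acid 1 (C3, C4 and all of ring A) + amide acetal 2 (C2) + (S)-citronellal 4 (the whole C10 chain with its stereocentre).
- Ring order: ring B is bought; rings C and A form together in step 3.

Assumption: 4 is used at ≥98% ee, and (S)-MeO-F12-BIPHEP is taken to induce the same facial sense on a chromone as (S)-BINAP does on cyclohexenone (giving 2S); if the CD spectrum of 18 shows the opposite, the (R)-ligand is used.

## Route

Step 1
Reactants: 1 dehydroacetic acid (3-acetyl-4-hydroxy-6-methyl-2H-pyran-2-one); 2 N,N-dimethylformamide dimethyl acetal (1.1 equiv)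
Product: 3 3-[(2E)-3-(dimethylamino)prop-2-enoyl]-4-hydroxy-6-methyl-2H-pyran-2-one
Conditions: PhMe, 60–80 °C, 3 h
Reagents that add atoms: none
Why: Enaminone formation by amide-acetal condensation: the acetyl CH3 of the tricarbonyl unit condenses much faster than the 6-methyl group, which masks it against the base of step 2 and installs the future C2; no stereocentre is formed.

Step 2
Reactants: 3 enaminone; 4 (S)-citronellal [(3S)-3,7-dimethyloct-6-enal] (1.2 equiv)
Product: 7 (4S)-1-{3-[(2E)-3-(dimethylamino)prop-2-enoyl]-4-hydroxy-2-oxo-2H-pyran-6-yl}-4,8-dimethylnon-7-en-2-yl acetate (about 1:1 at the carbinol carbon), via dilithio dianion 5 (not isolated), via dilithium aldolate 6 (not isolated)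
Conditions: LiN(iPr)2 (LDA, 2.3 equiv), THF, −78 → −30 °C; 4, −78 °C; Ac2O (1.2 equiv), −78 → 0 °C; aq NH4Cl
Reagents that add atoms: acetic anhydride, CC(=O)OC(C)=O
Why: Vinylogous aldol addition of a 4-hydroxy-2-pyranone dianion (the dianion chemistry known for triacetic acid lactone): after O-deprotonation the 6-methyl group is the only acidic C–H left, its carbanion adds 1,2 to the aldehyde, the hard alkoxide is acetylated in preference to the delocalised 4-olate, the citronellal stereocentre is untouched, and the new carbinol centre is erased in step 3.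

Step 3
Reactants: 7 acetoxy enaminone
Product: 11 5,7-dihydroxy-6-[(1E,3S)-3,7-dimethylocta-1,6-dien-1-yl]-4H-chromen-4-one, via pyranopyrandione acetate 8 (not isolated), via dienyl pyranopyrandione 9 (not isolated), via potassium acylketene dienolate 10 (not isolated)
Conditions: AcOH–PhMe 1:4, 100 °C, 2 h, then evaporate (PhMe chase); residue in THF added slowly to KN(SiMe3)2 (KHMDS, 4.5 equiv), THF, 0.01 M, −78 → 45 °C; 0.5 M HCl, 0 °C
Reagents that add atoms: none
Why: Proposed new method: acid-promoted addition–elimination of the only free hydroxyl onto the enaminone (the standard chromone-type closure) first fixes O1 and hence the 6-regiochemistry, then KHMDS expels acetate (E1cB) and deprotonates the dienyl chain of 9 at its allylic CH2, the extended lactone enolate fragments in a vinylogous E1cB sense to acylketene dienolate 10, whose O-closure only regenerates 9 while the irreversible C6-to-C5 closure (6π electrocyclisation or intramolecular C-acylation) and tautomerisation give aromatic ring A and shift the double bond into the less strained E-styrene position next to the untouched C3'' centre; the closest known reaction types are E1cB ketene formation from enolates of aryl acetoacetates, the dienylketene electrocyclisation that ends the Danheiser benzannulation, and the alkoxide-mediated conversion of triacetic lactone methyl ether into phloroglucinol monomethyl ether.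

Step 4
Reactants: 11 dihydroxychromone
Product: 12 7-(tert-butyldimethylsilyloxy)-6-[(1E,3S)-3,7-dimethylocta-1,6-dien-1-yl]-5-hydroxy-4H-chromen-4-one
Conditions: TBSCl (1.1 equiv), imidazole (2.2 equiv), DMF, 0 → 23 °C
Reagents that add atoms: tert-butyldimethylsilyl chloride, CC(C)(C)[Si](C)(C)Cl
Why: Chemoselective phenol silylation: the 5-OH is hydrogen-bonded to C4=O and flanked by the alkenyl group, so only the acidic 7-OH reacts, which removes the proton that would deactivate the enone and quench aryl-rhodium in step 7.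

Step 5
Reactants: 13 4-bromocatechol
Product: 14 4-bromo-1,2-bis(tert-butyldimethylsilyloxy)benzene
Conditions: TBSCl (2.3 equiv), imidazole (5 equiv), DMF, 23 °C
Reagents that add atoms: tert-butyldimethylsilyl chloride, CC(C)(C)[Si](C)(C)Cl
Why: Standard imidazole-promoted silyl ether formation on both phenols gives a catechol mask that is removed later by fluoride without acid or base.

Step 6
Reactants: 14 aryl bromide
Product: 17 [3,4-bis(tert-butyldimethylsilyloxy)phenyl]boronic acid, via aryllithium 15 (not isolated), via lithium triisopropoxyborate 16 (not isolated)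
Conditions: n-BuLi (1.05 equiv), THF, −78 °C; B(OiPr)3 (1.5 equiv), −78 → 0 °C; 1 M HCl, 0 °C, brief
Reagents that add atoms: triisopropyl borate, CC(C)OB(OC(C)C)OC(C)C; water, O
Why: Bromine–lithium exchange followed by borylation and hydrolysis: lithium sits meta and para to the silyloxy groups, so no oxygen-to-carbon silyl shift can occur.

Step 7
Reactants: 12 chromone; 17 boronic acid (2.5 equiv)
Product: 18 (2S)-2-[3,4-bis(tert-butyldimethylsilyloxy)phenyl]-7-(tert-butyldimethylsilyloxy)-6-[(1E,3S)-3,7-dimethylocta-1,6-dien-1-yl]-5-hydroxychroman-4-one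
Conditions: [Rh(OH)(cod)]2 (2.5 mol %), (S)-MeO-F12-BIPHEP (5.5 mol %), CH2Cl2–H2O 10:1, 25 °C
Reagents that add atoms: none
Why: Hayashi–Miyaura-type asymmetric 1,4-addition of an arylboronic acid to a chromone: the electron-poor biaryl diphosphine keeps monovalent rhodium active at room temperature so that neither ring opening nor 1,2-addition competes, the (S)-ligand delivers the aryl group to the Re face of C2 and sets 2S regardless of the remote C3'' centre, and the unactivated alkenes are not acceptors for aryl-rhodium.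

Step 8
Reactants: 18 tris-silyl flavanone
Product: 19 (2S)-2-(3,4-dihydroxyphenyl)-6-[(1E,3S)-3,7-dimethylocta-1,6-dien-1-yl]-5,7-dihydroxychroman-4-one (CNP0230070.1)
Conditions: Et3N·3HF (3 equiv), THF, 0 → 23 °C
Reagents that add atoms: none
Why: Fluoride cleavage of aryl silyl ethers in a weakly acidic medium: no base is present, so retro-oxa-Michael racemisation of C2 cannot start, and the medium is too weakly acidic to protonate the electron-rich styrene.

## Compound list
1 | dehydroacetic acid | CC(=O)C1=C(O)C=C(C)OC1=O | starting material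
2 | N,N-dimethylformamide dimethyl acetal | COC(OC)N(C)C | starting material
3 | 3-[(2E)-3-(dimethylamino)prop-2-enoyl]-4-hydroxy-6-methyl-2H-pyran-2-one | CN(C)/C=C/C(=O)C1=C(O)C=C(C)OC1=O | intermediate
4 | (S)-citronellal | CC(C)=CCC[C@H](C)CC=O | starting material
5 | dilithio dianion of 3 (4-olate, 6-methylene carbanion) | [Li+].[Li+].[CH2-]C1=CC([O-])=C(C(=O)/C=C/N(C)C)C(=O)O1 | intermediate
6 | dilithium aldolate from 5 and 4 | [Li+].[Li+].CN(C)/C=C/C(=O)C1=C([O-])C=C(CC([O-])C[C@@H](C)CCC=C(C)C)OC1=O | intermediate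
7 | (4S)-1-{3-[(2E)-3-(dimethylamino)prop-2-enoyl]-4-hydroxy-2-oxo-2H-pyran-6-yl}-4,8-dimethylnon-7-en-2-yl acetate | CN(C)/C=C/C(=O)C1=C(O)C=C(CC(OC(C)=O)C[C@@H](C)CCC=C(C)C)OC1=O | intermediate
8 | (4S)-1-(4,5-dioxo-4H,5H-pyrano[4,3-b]pyran-7-yl)-4,8-dimethylnon-7-en-2-yl acetate | CC(=O)OC(CC1=CC2=C(C(=O)C=CO2)C(=O)O1)C[C@@H](C)CCC=C(C)C | intermediate
9 | 7-[(1E,4S)-4,8-dimethylnona-1,7-dien-1-yl]-4H,5H-pyrano[4,3-b]pyran-4,5-dione | O=C1C=COC2=C1C(=O)OC(/C=C/C[C@@H](C)CCC=C(C)C)=C2 | intermediate
10 | potassium acylketene dienolate (ring-opened 9 anion) | [K+].O=C=C1C(=O)C=CO/C1=C/C([O-])=C/C=C/[C@@H](C)CCC=C(C)C | intermediate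
11 | 5,7-dihydroxy-6-[(1E,3S)-3,7-dimethylocta-1,6-dien-1-yl]-4H-chromen-4-one | CC(C)=CCC[C@H](C)/C=C/c1c(O)cc2OC=CC(=O)c2c1O | intermediate
12 | 7-O-TBS ether of 11 | CC(C)=CCC[C@H](C)/C=C/c1c(O[Si](C)(C)C(C)(C)C)cc2OC=CC(=O)c2c1O | intermediate
13 | 4-bromocatechol | Oc1ccc(Br)cc1O | starting material
14 | 4-bromo-1,2-bis(tert-butyldimethylsilyloxy)benzene | CC(C)(C)[Si](C)(C)Oc1ccc(Br)cc1O[Si](C)(C)C(C)(C)C | intermediate
15 | 3,4-bis(tert-butyldimethylsilyloxy)phenyllithium | [Li]c1ccc(O[Si](C)(C)C(C)(C)C)c(O[Si](C)(C)C(C)(C)C)c1 | intermediate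
16 | lithium [3,4-bis(tert-butyldimethylsilyloxy)phenyl]triisopropoxyborate | [Li+].CC(C)O[B-](OC(C)C)(OC(C)C)c1ccc(O[Si](C)(C)C(C)(C)C)c(O[Si](C)(C)C(C)(C)C)c1 | intermediate
17 | [3,4-bis(tert-butyldimethylsilyloxy)phenyl]boronic acid | OB(O)c1ccc(O[Si](C)(C)C(C)(C)C)c(O[Si](C)(C)C(C)(C)C)c1 | intermediate
18 | (2S)-tris-TBS flavanone | CC(C)=CCC[C@H](C)/C=C/c1c(O[Si](C)(C)C(C)(C)C)cc2c(c1O)C(=O)C[C@@H](c1ccc(O[Si](C)(C)C(C)(C)C)c(O[Si](C)(C)C(C)(C)C)c1)O2 | intermediate
19 | (2S)-2-(3,4-dihydroxyphenyl)-6-[(1E,3S)-3,7-dimethylocta-1,6-dien-1-yl]-5,7-dihydroxychroman-4-one | CC(C)=CCC[C@H](C)/C=C/c1c(O)cc2c(c1O)C(=O)C[C@@H](c1ccc(O)c(O)c1)O2 | target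

## Step count
Total steps: 8. Longest linear sequence: 6 (steps 1, 2, 3, 4, 7, 8).

## Steps most likely to fail

**Step 3.** The lactone enolate may be inert towards ketene formation, may oligomerise through the electrophilic C2, or may give some Z-styrene.
- The fallback replaces the ketene pathway with a discrete ester and a classical condensation. It sets out from 7.
- Only the acid stage is run. Acetate is then eliminated with DBU (CH2Cl2, 23 °C) and 9 is isolated.
- NaOMe (1.05 equiv) in MeOH at 0 °C opens the lactone to methyl 2-[(3E,6S)-6,10-dimethyl-2-oxoundeca-3,9-dien-1-yl]-4-oxo-4H-pyran-3-carboxylate F1.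
- A dianion Dieckmann condensation (LiN(iPr)2, 2.5 equiv, THF, −78 → 0 °C) then closes ring A with the same regiochemistry and comes back to the route at 11.

**Step 2.** A dianion of an enaminone-bearing pyranone has no direct precedent, and enolisation of 4 or attack on the enaminone may win.
- The fallback reverses the order in which the pyranone is armed. It sets out from 4.
- Commercial triacetic acid lactone (4-hydroxy-6-methyl-2H-pyran-2-one) has an established LDA-mediated vinylogous aldol chemistry. It is added to 4 with in-situ acetylation to give (4S)-1-(4-hydroxy-2-oxo-2H-pyran-6-yl)-4,8-dimethylnon-7-en-2-yl acetate F2.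
- O-Acylation and acyl shift with AcOH, DCC and DMAP (PhMe, 60–80 °C) gives (4S)-1-(3-acetyl-4-hydroxy-2-oxo-2H-pyran-6-yl)-4,8-dimethylnon-7-en-2-yl acetate F3.
- Condensation of F3 with 2 comes back to the route at 7.

**Step 7.** The electron-rich, 6-substituted chromone may react slowly or with eroded selectivity.
- The fallback separates bond formation from stereocontrol. It sets out from 12.
- The more active ligand-free [Rh(OH)(cod)]2 adds 17 to give the 1:1 C2-epimer mixture (2RS)-2-[3,4-bis(tert-butyldimethylsilyloxy)phenyl]-7-(tert-butyldimethylsilyloxy)-6-[(1E,3S)-3,7-dimethylocta-1,6-dien-1-yl]-5-hydroxychroman-4-one F4.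
- A kinetic resolution by asymmetric transfer hydrogenation (Cp*RhCl[(R,R)-TsDPEN], HCO2H–Et3N, EtOAc, 23 °C) reduces only the 2R epimer. This gives the cis alcohol (2R,4R)-2-[3,4-bis(tert-butyldimethylsilyloxy)phenyl]-7-(tert-butyldimethylsilyloxy)-6-[(1E,3S)-3,7-dimethylocta-1,6-dien-1-yl]chromane-4,5-diol F5.
- Chromatographic removal of F5 leaves the 2S epimer and comes back to the route at 18.

Further compounds
F1 | step 3 | methyl 2-[(3E,6S)-6,10-dimethyl-2-oxoundeca-3,9-dien-1-yl]-4-oxo-4H-pyran-3-carboxylate | COC(=O)C1=C(CC(=O)/C=C/C[C@@H](C)CCC=C(C)C)OC=CC1=O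
F2 | step 2 | (4S)-1-(4-hydroxy-2-oxo-2H-pyran-6-yl)-4,8-dimethylnon-7-en-2-yl acetate | CC(=O)OC(CC1=CC(O)=CC(=O)O1)C[C@@H](C)CCC=C(C)C
F3 | step 2 | (4S)-1-(3-acetyl-4-hydroxy-2-oxo-2H-pyran-6-yl)-4,8-dimethylnon-7-en-2-yl acetate | CC(=O)OC(CC1=CC(O)=C(C(C)=O)C(=O)O1)C[C@@H](C)CCC=C(C)C
F4 | step 7 | (2RS)-2-[3,4-bis(tert-butyldimethylsilyloxy)phenyl]-7-(tert-butyldimethylsilyloxy)-6-[(1E,3S)-3,7-dimethylocta-1,6-dien-1-yl]-5-hydroxychroman-4-one | CC(C)=CCC[C@H](C)/C=C/c1c(O[Si](C)(C)C(C)(C)C)cc2c(c1O)C(=O)CC(c1ccc(O[Si](C)(C)C(C)(C)C)c(O[Si](C)(C)C(C)(C)C)c1)O2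
F5 | step 7 | (2R,4R)-2-[3,4-bis(tert-butyldimethylsilyloxy)phenyl]-7-(tert-butyldimethylsilyloxy)-6-[(1E,3S)-3,7-dimethylocta-1,6-dien-1-yl]chromane-4,5-diol | CC(C)=CCC[C@H](C)/C=C/c1c(O[Si](C)(C)C(C)(C)C)cc2c(c1O)[C@H](O)C[C@H](c1ccc(O[Si](C)(C)C(C)(C)C)c(O[Si](C)(C)C(C)(C)C)c1)O2
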